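**Plan**
- The alkyne carbon on C5' of ring B (the thiophene carrying the side chain) is a ketone carbon at the dehydrated oxidation level, so the C≡C bond is traced back to a 5'-acyl group whose only α-hydrogens lie on the chain side.
- Ring B is then cut at S–C2' and at C4'–C5'. C5' becomes the doubly activated CH2 (between S and C=O) of an α-mercapto ketone that carries the whole four-carbon chain with its isovalerate. C2'–C3'–C4' become a (Z)-β-chloro enal built on ring A (the thiophene bearing CH2O) with its senecioate.
- Forward, ring A is bought: thiophen-2-ylmethanol is acetylated at C5, esterified and chloroformylated. The chain comes from 5-hydroxypentan-2-one by acylation, kinetic silyl enol ether formation, bromination and NaSH.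
- Ring B is closed by thiolate substitution and aldol condensation; the ketone is then dehydrated to the alkyne through its enol nonaflate.
- The target has no stereocentre and no stereogenic double bond. The only geometric element on the way is the Z chloro enal (Cl cis to CHO), set in the chloroformylation and consumed in the ring closure.

Key step: step 8

Assumption: the target is taken as drawn, an achiral bithiophene diester; each fragment carries its own ester from the start, so the two primary alcohols never have to be told apart.

**Step 1**
Reactants: 1 thiophen-2-ylmethanol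
Product: 3 1-[5-(hydroxymethyl)thiophen-2-yl]ethan-1-one, via dilithio species 2 (not isolated)
Conditions: n-BuLi (2.2 equiv), THF, −78 → 0 °C; MeC(O)N(OMe)Me, −78 °C → rt; aq. NH4Cl
Reagents that add atoms: N-methoxy-N-methylacetamide, CC(=O)N(C)OC
Why: After O-deprotonation the second equivalent of base removes the most acidic ring hydrogen at the free α-position C5 (α-lithiation of thiophene), and the C-lithium end alone attacks the amide in a Weinreb ketone synthesis whose chelated tetrahedral adduct stops at the ketone.

**Step 2**
Reactants: 3 1-[5-(hydroxymethyl)thiophen-2-yl]ethan-1-one; 4 3-methylbut-2-enoic acid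
Product: 5 (5-acetylthiophen-2-yl)methyl 3-methylbut-2-enoate
Conditions: DCC, DMAP (cat.), CH2Cl2, 0 °C → rt
Reagents that add atoms: none
Why: Steglich esterification of a primary alcohol proceeds under near-neutral conditions that should leave the ketone alone and keep the enoate double bond in conjugation.

**Step 3**
Reactants: 5 (5-acetylthiophen-2-yl)methyl 3-methylbut-2-enoate
Product: 6 (Z)-[5-(1-chloro-3-oxoprop-1-en-1-yl)thiophen-2-yl]methyl 3-methylbut-2-enoate
Conditions: POCl3 (3 equiv), DMF, 0 → 55 °C; then ice, aq. NaOAc
Reagents that add atoms: N,N-dimethylformamide, CN(C)C=O; phosphoryl chloride, O=P(Cl)(Cl)Cl; water, O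
Why: Vilsmeier–Haack–Arnold chloroformylation of an aryl methyl ketone gives the β-chloro enal, the Z isomer (Cl cis to CHO, thienyl trans to it) being favoured because the iminium precursor sets its CH=NMe2 group away from the aryl ring; the acyl-deactivated thiophene and the ester should not react.

**Step 4**
Reactants: 7 5-hydroxypentan-2-one; 8 3-methylbutanoyl chloride
Product: 9 4-oxopentyl 3-methylbutanoate
Conditions: pyridine, DMAP (cat.), CH2Cl2, 0 °C → rt
Reagents that add atoms: none
Why: DMAP-catalysed acylation of the primary hydroxyl (nucleophilic acyl substitution) drains the open-chain hydroxy ketone from its cyclic hemiketal form and gives the keto ester.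

**Step 5**
Reactants: 9 4-oxopentyl 3-methylbutanoate
Product: 10 4-[(trimethylsilyl)oxy]pent-4-en-1-yl 3-methylbutanoate
Conditions: LiN(iPr)2 (1.1 equiv), Me3SiCl (1.5 equiv, present from the start), THF, −78 °C; Et3N, pentane, filtration
Reagents that add atoms: chlorotrimethylsilane, C[Si](C)(C)Cl
Why: Kinetic enolate formation with a hindered amide base at −78 °C takes the unhindered methyl hydrogens of the ketone (faster than the internal CH2 or the hindered ester α-CH2), and silylation in situ fixes the less substituted silyl enol ether before equilibration.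

**Step 6**
Reactants: 10 4-[(trimethylsilyl)oxy]pent-4-en-1-yl 3-methylbutanoate
Product: 11 5-bromo-4-oxopentyl 3-methylbutanoate
Conditions: NBS (1.05 equiv), NaHCO3, THF, −78 → 0 °C; aq. work-up
Reagents that add atoms: N-bromosuccinimide, O=C1CCC(=O)N1Br
Why: Electrophilic bromination of a silyl enol ether occurs only at the enol carbon, so the halogen is placed regiospecifically on the former methyl group and the ester is untouched.

**Step 7**
Reactants: 11 5-bromo-4-oxopentyl 3-methylbutanoate
Product: 12 4-oxo-5-sulfanylpentyl 3-methylbutanoate
Conditions: NaSH (2 equiv), degassed THF/H2O, −10 → 0 °C, inverse addition; AcOH quench; used at once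
Reagents that add atoms: sodium hydrosulfide, [Na+].[SH-]
Why: SN2 displacement at an α-bromo ketone is very fast, so excess hydrosulfide at low temperature should give the thiol before thioether formation or ester cleavage can compete, and immediate use forestalls reversible self-addition and air oxidation.

**Step 8**
Reactants: 6 (Z)-[5-(1-chloro-3-oxoprop-1-en-1-yl)thiophen-2-yl]methyl 3-methylbut-2-enoate; 12 4-oxo-5-sulfanylpentyl 3-methylbutanoate
Product: 15 {5'-[4-(3-methylbutanoyloxy)butanoyl]-2,2'-bithiophen-5-yl}methyl 3-methylbut-2-enoate, via vinyl sulfide 13 (not isolated), via aldol adduct 14 (not isolated)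
Conditions: Et3N (2.5 equiv), degassed MeCN, 0 → 50 °C
Reagents that add atoms: none
Why: Triethylamine forms the thiolate of 12, which adds to the chlorine-bearing carbon of 6 and expels chloride (addition–elimination at a vinylic carbon, with retention), so the S–C2' bond is made and sulfur sits cis to the formyl group in 13. The CH2 between sulfur and the ketone is then the most acidic site; its enolate attacks the aldehyde in a 5-(enolexo)-exo-trig aldol closure that makes C4'–C5' (14), and E1cB loss of water aromatises ring B. The closest known reaction type is the Fiesselmann-type condensation of β-chlorovinyl aldehydes with α-mercapto esters and ketones, which gives 5-aryl-2-acylthiophenes. No stereocentre is created in the product, since both sp3 centres of 14 are erased on dehydration, and any E isomer of 6 should converge because the push-pull double bond of the vinyl sulfide equilibrates by reversible thiolate addition. The selectivity needed is enolisation at the sulfur-flanked methylene and not at the other α-carbon of the ketone; it is secured by the double activation (S and C=O) and by the alternative being a seven-membered ring with no aromatic gain. The mild amine base should spare both esters and the β,β-disubstituted enoate.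

**Step 9**
Reactants: 15 {5'-[4-(3-methylbutanoyloxy)butanoyl]-2,2'-bithiophen-5-yl}methyl 3-methylbut-2-enoate
Product: 17 {5'-[4-(3-methylbutanoyloxy)but-1-yn-1-yl]-2,2'-bithiophen-5-yl}methyl 3-methylbut-2-enoate, via enol nonaflate 16 (not isolated)
Conditions: n-C4F9SO2F (1.3 equiv), phosphazene base P2-Et (2.3 equiv), DMF, −30 °C → rt
Reagents that add atoms: none
Why: One-pot enolate O-sulfonylation and anti E2 elimination (ketone-to-alkyne dehydration via the alkenyl nonaflate) can give only the alkyne on C5', because the ketone has hydrogens on one side only; the non-nucleophilic base is too weak to enolise the esters, and the sulfonyl fluoride, present from the start, traps the ketone enolate as it forms.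

**Compound list**
1 | thiophen-2-ylmethanol | OCc1cccs1 | starting material
2 | lithium (5-lithiothiophen-2-yl)methanolate (dilithio species) | [Li]OCc1ccc([Li])s1 | intermediate
3 | 1-[5-(hydroxymethyl)thiophen-2-yl]ethan-1-one | CC(=O)c1ccc(CO)s1 | intermediate
4 | 3-methylbut-2-enoic acid | CC(C)=CC(=O)O | starting material
5 | (5-acetylthiophen-2-yl)methyl 3-methylbut-2-enoate | CC(=O)c1ccc(COC(=O)C=C(C)C)s1 | intermediate
6 | (Z)-[5-(1-chloro-3-oxoprop-1-en-1-yl)thiophen-2-yl]methyl 3-methylbut-2-enoate | O=C/C=C(\Cl)c1ccc(COC(=O)C=C(C)C)s1 | intermediate
7 | 5-hydroxypentan-2-one | CC(=O)CCCO | starting material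
8 | 3-methylbutanoyl chloride | CC(C)CC(=O)Cl | starting material
9 | 4-oxopentyl 3-methylbutanoate | CC(C)CC(=O)OCCCC(C)=O | intermediate
10 | 4-[(trimethylsilyl)oxy]pent-4-en-1-yl 3-methylbutanoate | CC(C)CC(=O)OCCCC(=C)O[Si](C)(C)C | intermediate
11 | 5-bromo-4-oxopentyl 3-methylbutanoate | CC(C)CC(=O)OCCCC(=O)CBr | intermediate
12 | 4-oxo-5-sulfanylpentyl 3-methylbutanoate | CC(C)CC(=O)OCCCC(=O)CS | intermediate
13 | (Z)-[5-(1-{[5-(3-methylbutanoyloxy)-2-oxopentyl]sulfanyl}-3-oxoprop-1-en-1-yl)thiophen-2-yl]methyl 3-methylbut-2-enoate (vinyl sulfide) | O=C/C=C(\SCC(=O)CCCOC(=O)CC(C)C)c1ccc(COC(=O)C=C(C)C)s1 | intermediate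
14 | {5-[4-hydroxy-5-(4-(3-methylbutanoyloxy)butanoyl)-4,5-dihydrothiophen-2-yl]thiophen-2-yl}methyl 3-methylbut-2-enoate (aldol adduct; mixture of diastereomers, both centres lost on dehydration) | CC(C)=CC(=O)OCc1ccc(C2=CC(O)C(C(=O)CCCOC(=O)CC(C)C)S2)s1 | intermediate
15 | {5'-[4-(3-methylbutanoyloxy)butanoyl]-2,2'-bithiophen-5-yl}methyl 3-methylbut-2-enoate | CC(C)=CC(=O)OCc1ccc(-c2ccc(C(=O)CCCOC(=O)CC(C)C)s2)s1 | intermediate
16 | (Z)-{5'-[4-(3-methylbutanoyloxy)-1-(nonafluorobutanesulfonyloxy)but-1-en-1-yl]-2,2'-bithiophen-5-yl}methyl 3-methylbut-2-enoate (enol nonaflate, Z expected) | CC(C)=CC(=O)OCc1ccc(-c2ccc(/C(OS(=O)(=O)C(F)(F)C(F)(F)C(F)(F)C(F)(F)F)=C/CCOC(=O)CC(C)C)s2)s1 | intermediate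
17 | {5'-[4-(3-methylbutanoyloxy)but-1-yn-1-yl]-2,2'-bithiophen-5-yl}methyl 3-methylbut-2-enoate (CNP0114739.0) | CC(C)=CC(=O)OCc1ccc(-c2ccc(C#CCCOC(=O)CC(C)C)s2)s1 | target

**Step count**
Total: 9 steps (convergent). Longest linear sequence: 6 steps (steps 4, 5, 6, 7, 8, 9, from 5-hydroxypentan-2-one); the ring A arm needs 5 (steps 1, 2, 3, 8, 9).

**Steps most likely to fail**

Step 9. The ketone enolate may be diverted before sulfonylation by an O→C shift of the isovaleryl group through a five-membered tetrahedral intermediate. The strong base may also strip isovalerate from the homopropargylic position of the product, giving a conjugated enyne. The fallback sets out from 15 and avoids strong base altogether. Condensation with semicarbazide hydrochloride and NaOAc in ethanol should give {5'-[1-(carbamoylhydrazinylidene)-4-(3-methylbutanoyloxy)butyl]-2,2'-bithiophen-5-yl}methyl 3-methylbut-2-enoate F1 (C=N geometry uncontrolled and of no consequence). Oxidative ring closure with SeO2 in acetic acid should then give {5'-[5-(2-(3-methylbutanoyloxy)ethyl)-1,2,3-selenadiazol-4-yl]-2,2'-bithiophen-5-yl}methyl 3-methylbut-2-enoate F2. Thermolysis of this selenadiazole in o-dichlorobenzene at about 180 °C extrudes nitrogen and selenium and returns to the route at the target 17.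

Step 8. The free mercapto ketone may be lost to self-condensation or disulfide formation before it reaches the chloro enal, or the sequence may stall at the open vinyl sulfide. The fallback reverses the order in which sulfur is attached and needs no free thiol. It sets out from 6, which with Na2S·9H2O in DMF at 0 °C → rt should give sodium (Z)-1-(5-{[(3-methylbut-2-enoyl)oxy]methyl}thiophen-2-yl)-3-oxoprop-1-ene-1-thiolate F3 by addition–elimination. Bromo ketone 11 is then added; S-alkylation rejoins the route at vinyl sulfide 13, which K2CO3 in the same flask should close and dehydrate to 15.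

Step 7. The first-formed thiolate may attack a second molecule of bromo ketone to give the thioether, hydrosulfide may cleave the ester, and the thiol may oxidise during isolation. The fallback sets out from 11 and introduces sulfur in protected form. Triphenylmethanethiol and Et3N in CH2Cl2 should give 4-oxo-5-[(triphenylmethyl)sulfanyl]pentyl 3-methylbutanoate F4, a stable thioether that cannot alkylate twice. Trifluoroacetic acid and Et3SiH in CH2Cl2 at 0 °C then release the thiol under conditions that leave the ester intact, coming back to the route at 12 just before step 8.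

**Further compounds**
F1 | step 9 | {5'-[1-(carbamoylhydrazinylidene)-4-(3-methylbutanoyloxy)butyl]-2,2'-bithiophen-5-yl}methyl 3-methylbut-2-enoate | CC(C)=CC(=O)OCc1ccc(-c2ccc(C(CCCOC(=O)CC(C)C)=NNC(N)=O)s2)s1
F2 | step 9 | {5'-[5-(2-(3-methylbutanoyloxy)ethyl)-1,2,3-selenadiazol-4-yl]-2,2'-bithiophen-5-yl}methyl 3-methylbut-2-enoate | CC(C)=CC(=O)OCc1ccc(-c2ccc(-c3nn[se]c3CCOC(=O)CC(C)C)s2)s1
F3 | step 8 | sodium (Z)-1-(5-{[(3-methylbut-2-enoyl)oxy]methyl}thiophen-2-yl)-3-oxoprop-1-ene-1-thiolate | O=C/C=C(\[S-])c1ccc(COC(=O)C=C(C)C)s1.[Na+]
F4 | step 7 | 4-oxo-5-[(triphenylmethyl)sulfanyl]pentyl 3-methylbutanoate | CC(C)CC(=O)OCCCC(=O)CSC(c1ccccc1)(c1ccccc1)c1ccccc1
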